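Is there anything left to gain by waiting until 2.0 d in this flask, and what will it hold then?

| flask | E | G | remark | time |
|---|---|---|---|---|
| beta | 0.064 M | 0.95 equiv | the very flask that is asked about, followed so far |  |
| gamma | 0.096 M | 0.95 equiv | run made earlier |  |
| flask | 0.064 M | 0.950 equiv |  | 2.0 d |

| run | time / h | E / % | D / % | J / % |
|---|---|---|---|---|
| beta | 1.33 | 25.1 | 11.6 | 32.9 |
| beta | 4.00 | 22.8 | 11.7 | 35.4 |
| beta | 6.00 | 22.4 | 11.2 | 35.1 |
| beta | 10.0 | 21.7 | 11.2 | 35.0 |
| beta | 15.0 | 21.6 | 11.2 | 35.8 |
| beta | 20.0 | 22.3 | 11.3 | 35.3 |
| beta | 25.0 | 21.6 | 11.4 | 35.3 |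
| gamma | 2.50 | 22.7 | 11.2 | 35.1 |
| gamma | 4.00 | 22.8 | 11.5 | 35.6 |
| gamma | 6.00 | 22.7 | 10.9 | 35.0 |
| gamma | 10.0 | 22.0 | 11.2 | 35.1 |
| gamma | 15.0 | 22.4 | 11.1 | 34.7 |
| gamma | 20.0 | 22.0 | 11.6 | 34.7 |
| gamma | 30.0 | 22.2 | 11.1 | 35.3 |

(each reading ± 0.3 percentage points)

* why nothing more happens at 2.0 d, or that something still does (all of E has reacted / it is still moving / G has run out first)
* share of the E used up at 2.0 d
* D at 2.0 d, in percent of the E charged
* J at 2.0 d, in percent of the E charged
* X at 2.0 d, in percent of the E charged
* amount of D if the flask were left three thousand times as long, in percent of the E charged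

- the numbers in the tables scatter with a standard deviation of 0.3 percentage points
- what may be going on: 2 G -> L; E <-> Z; G + D -> Q; D <-> X; E + G -> D; E + G -> J; G + J -> Q
- what has gone from E into another species counts as reacted, even if it can come back
- the reaction counts as stopped when no species that holds the E changes by six tenths of a point or more over the second half of the time

The rate of E + G → D or E + G → J is a rate constant times [E] times [G], so while E is still present, a flat E means the factor [G] has dropped out. The beta run, which is this flask followed so far, reads E at 21.7% after 10.0 h and 21.6% after 25.0 h, and the gamma run, charged at 0.096 M instead of 0.064 M, ends at 22.2%. I therefore take G for the limiting reagent, the charge that is used up first and caps how far reaction goes while E stands at 21.6%, and I carry the last beta readings forward to 2.0 d: conversion 78.4%, D 11.4%, J 35.3%.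

X is not read, but G can be counted, since each D, J and X holds one G and each Q and L holds two. The charge of 0.95 equiv, less D and J, leaves 48.3% of the E charged; this is the G gap, the G that must sit in X, Q and L together if none of it remains free. It gives me their weighted sum but not X by itself, so my own reckoning puts no number on X.

The forecast says G has run out first, with conversion 78%, D 11.2%, J 35.2%, X 4% (between 0% and 14.5%) and long-standing D 10.5%, adding of X that “The data cannot fix it more closely”.

The flask gives G has run out first, with G at 0% of its charge at 2.0 d, conversion 77.9%, D 11.4%, J 35.2%, X 10.8% and long-standing D 11.4%.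

    2 G → L (k = 0.186 /M/min)
    E ⇌ Z (K = 0.540, k = 0.586 /min)
    G + D → Q (k = 0.503 /M/min)
    D ⇌ X (K = 0.941, k = 0.0562 /min)
    E + G → D (k = 0.493 /M/min)
    E + G → J (k = 0.641 /M/min)
    G + J → Q (k = 0.0677 /M/min)

In this flask Q stands at 8.58% and L at 0.00655 M, so X, two G per Q and two G per L come to 48.4% of the E charged, beside the gap of 48.3% from the readings. The neighbouring flask with 1.60 equiv of G ends with G at 0% and E at 9.20%; its D of 11.8% and J of 43.2% give a gap of 105%. There X at 11.1%, Q at 19.8% and L at 0.0174 M, counted the same way, come to 105%.

(The readings were generated by integration with made-up constants, noise included.)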